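**Time and plateau.** From 4.00 d to 8.00 d, the target in Wednesday's flask reads 41.7%, 42.7% and 42.4%. Its electrophile falls from 18.7% to 8.4% over the same days. So electrophile is still being spent, and over those days the target gains 0.7 percentage points while the electrophile loses 10 points. This is the flask asked about.

| setting | Wednesday's | Saturday's | flask |
|---|---|---|---|
| electrophile | 0.50 M | 0.25 M | 0.50 M |
| nucleophile | 0.40 M | 0.40 M | 0.400 M |
| free base | 1 M | 1 M | 1.00 M |
| protic impurity | 0.50 M | 0.50 M | 0.500 M |
| temperature | 70 °C | 65 °C | 70 °C |
| remark | the very flask that is asked about, followed so far | run made earlier |  |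
| time |  |  | 8.0 d |

| run | time / d | target / % | electrophile / % |
|---|---|---|---|
| Wednesday's | 0.500 | 32.6 | 55.9 |
| Wednesday's | 1.67 | 39.9 | 34.3 |
| Wednesday's | 3.00 | 41.2 | 23.8 |
| Wednesday's | 4.00 | 41.7 | 18.7 |
| Wednesday's | 6.00 | 42.7 | 11.5 |
| Wednesday's | 8.00 | 42.4 | 8.4 |
| Saturday's | 0.833 | 46.0 | 41.6 |
| Saturday's | 1.25 | 54.0 | 32.0 |
| Saturday's | 2.50 | 63.3 | 15.2 |
| Saturday's | 4.00 | 67.6 | 8.0 |
| Saturday's | 6.00 | 68.6 | 4.0 |
| Saturday's | 10.0 | 70.4 | 0.8 |

(each reading ± 0.5 percentage points)

- elm: at 8.0 d take out 90% of the target then present, then wait 8.0 d
- birch: change nothing and wait 8.0 d more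
- ash: at 8.0 d raise the temperature by 15 K, then wait 8.0 d
- maple: at 8.0 d add nucleophile, 50.0% of the amount charged, then wait 8.0 d

- removed target is counted in
- additions bring no volume worth counting

1. target, in percent of the electrophile first charged, at 8.0 d
2. what to do for the largest gain in target; "none" if nothing gains more than 2 percentage points (elm / birch / ash / maple / none)
3. target present, with what was taken out counted in, in percent of the electrophile first charged, after elm
4. target present, with what was taken out counted in, in percent of the electrophile first charged, after birch

**First way.** I suppose the rate of target formation follows the free nucleophile, so that is the concentration I watch. The last two readings of Wednesday's flask average 42.5%. That is my plateau, read from the flask itself.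

**Second way.** I suppose each target sets acid free, and that this acid protonates a second nucleophile. Let c_B and c_A be the charges of nucleophile and electrophile. For Wednesday's flask, c_B/(2 c_A) gives 40.0%. I call this Y, the two-for-one ceiling: the target, in percent of the electrophile charged, that the nucleophile pays for at two per target. In Wednesday's flask the nucleophile is then the limiting reagent.

**Where they part.** In Wednesday's flask the plateau stands 2.5 points above Y, while one reading scatters by 0.5 points. So Y cheats. It sends every acid to nucleophile, yet 1.00 M of free base could take some. Saturday's flask tests the rule differently. Its Y is 80.0%, but its target and electrophile together end at 71.2%. So Saturday's flask stays below Y: its electrophile reads 0.8% at 10.0 d, and its target is still rising, from 68.6% to 70.4%.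

**The options.** Y contains no time, temperature or removed target, so I expect birch, elm and ash to stay near the plateau. Maple raises Y by 20 points, but Wednesday's flask reads 8.4% of electrophile, so the electrophile bounds the gain. Its first reading shows 73.9% of the electrophile spent becoming target. If that early share holds after the addition, I expect about 6.2 points from maple, above the 2 points margin.

The forecast gives 42.6% (range 42.1% to 43.1%), 42.9% after elm and 42.9% after birch, and it picks maple for about 3 points where I reckon 6.2 points, holding that “Waiting, removing target or heating therefore gain almost nothing”.

**The result.** The flask gives 42.5%, with 43.0% after elm and 43.0% after birch, and maple gains 6.5 points.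

    electrophile + nucleophile → acid set free + target (k = 5.60 × 10⁻⁵ /M/s, Ea = 75.0 kJ/mol)
    nucleophile + acid set free ⇌ protonated nucleophile, settled at all times (K = 5500 /M, ΔH = 13.0 kJ/mol)
    acid set free + free base ⇌ salt of the base (K = 1.60 /M, k = 6.30 × 10⁻⁴ /M/s, Ea = 60.0 kJ/mol, ΔH = 24.0 kJ/mol)
    electrophile + protic impurity → quenched substrate (k = 8.10 × 10⁻⁶ /M/s, Ea = 76.0 kJ/mol)
    (constants at 70 °C)

At 8.00 d the flask holds 0.765% of its nucleophile free, 0.184 M of protonated nucleophile, 0.0172 M of salt of the base and 0.0110 M of acid set free. The result lies 2.5 points above Y. A neighbour flask charged with 1.2 M of electrophile has Y of 16.7%. It gives 19.9%, with 0.230% of its nucleophile free.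

The runs were computed for an exercise, and the scatter is random.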